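**Retrosynthetic overview**

1. Side-chain carbons are counted from the CH2 on the quinone (C1) to the CH2 on the cyclohexene ring (C25). The last operation is oxidative demethylation of the 1,4-dimethoxynaphthalene 32 to the quinone.
2. Key disconnection C17–C18 (sp3–sp2). C17 is an unbranched CH2 two carbons from C15 of the C14=C15 alkene, so it is the terminus of a latent conjugated diene C14=C15–C16=C17. C18 is the H-bearing carbon of the (E)-methyl-branched alkene C18=C19, the retron of a terminal alkyne. One-pot 9-BBN hydroboration of diene 30 and Suzuki–Miyaura coupling with alkenyl iodide 15 joins a C34 and a C19 half and completes the whole carbon skeleton.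
3. Eastern half 30: C8–C9 by copper-catalysed Grignard–tosylate coupling and C1–C2 by alkyne carboalumination/benzyl coupling. C7 comes from (R)-3-bromo-2-methylpropanol and C11 from (R)-citronellyl bromide, whose (E)-methyl becomes the diene by allylic oxidation and Wittig methylenation.
4. Western half 15: two alkyne carboalumination–iodination steps (C22=C23, C18=C19) around one alkyl–alkenyl Negishi coupling (C21–C22). The ring stereocentre comes from CBS reduction of enone 1 and chirality transfer in a Johnson–Claisen rearrangement.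
5. Rings: none is formed. The cyclohexene ring is bought as 1 (the Claisen step moves its double bond), the naphthalene as 24, and the quinone ring is unveiled last.

Key step: step 18

Remark: compounds 1, 10, 16, 20 and 24 are taken as purchasable; the CBS face selectivity in step 1 is assigned by analogy (alkenyl carbon as the large group).

**Step 1**
Reactants: 1 2,4,4-trimethylcyclohex-2-en-1-one
Product: 2 (1R)-2,4,4-trimethylcyclohex-2-en-1-ol
Conditions: (S)-2-methyl-CBS-oxazaborolidine (0.1 equiv), BH3·SMe2, THF, −20 °C; MeOH quench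
Reagents that add atoms: none
Why: Corey–Bakshi–Shibata reduction, in which the oxazaborolidine–borane complex binds the ketone with the methyl-bearing alkenyl carbon as the large group and delivers hydride to one carbonyl face, should set the (R)-carbinol centre that step 2 relays to the ring stereocentre.

**Step 2**
Reactants: 2 (1R)-2,4,4-trimethylcyclohex-2-en-1-ol
Product: 4 ethyl 2-[(1S)-2,6,6-trimethylcyclohex-2-en-1-yl]acetate, via ketene acetal 3 (not isolated)
Conditions: CH3C(OEt)3 (6 equiv), EtCO2H (cat.), 140–160 °C, EtOH distilled off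
Reagents that add atoms: triethyl orthoacetate, CC(OCC)(OCC)OCC
Why: Johnson–Claisen rearrangement: the suprafacial [3,3] shift of ketene acetal 3 forms the new C–C bond at the former C3 on the ring face that carried the C1–O bond, which should turn the (R)-carbinol into the (S)-ring stereocentre and move the double bond to the 2,3-position.

**Step 3**
Reactants: 4 ethyl 2-[(1S)-2,6,6-trimethylcyclohex-2-en-1-yl]acetate
Product: 5 2-[(1S)-2,6,6-trimethylcyclohex-2-en-1-yl]ethan-1-ol
Conditions: LiAlH4, Et2O, 0 °C to rt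
Reagents that add atoms: none
Why: LiAlH4 ester reduction leaves the trisubstituted ring alkene and the adjacent stereocentre untouched.

**Step 4**
Reactants: 5 2-[(1S)-2,6,6-trimethylcyclohex-2-en-1-yl]ethan-1-ol
Product: 6 (6S)-6-(2-iodoethyl)-1,5,5-trimethylcyclohex-1-ene
Conditions: I2, PPh3, imidazole, CH2Cl2, 0 °C to rt
Reagents that add atoms: iodine, II
Why: Appel-type iodination of an unhindered primary alcohol by SN2 displacement of the oxyphosphonium group.

**Step 5**
Reactants: 6 (6S)-6-(2-iodoethyl)-1,5,5-trimethylcyclohex-1-ene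
Product: 7 (6S)-6-(but-3-yn-1-yl)-1,5,5-trimethylcyclohex-1-ene
Conditions: LiC≡CH·H2NCH2CH2NH2, DMSO, rt
Reagents that add atoms: lithium acetylide (as its ethylenediamine complex), [Li]C#C
Why: SN2 alkylation of an acetylide by a primary iodide in a dipolar aprotic solvent should give the terminal alkyne without touching the remote stereocentre.

**Step 6**
Reactants: 7 (6S)-6-(but-3-yn-1-yl)-1,5,5-trimethylcyclohex-1-ene
Product: 9 (6S)-6-[(3E)-4-iodo-3-methylbut-3-en-1-yl]-1,5,5-trimethylcyclohex-1-ene, via alkenylalane 8 (not isolated)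
Conditions: AlMe3 (2.5 equiv), Cp2ZrCl2 (0.2 equiv), CH2Cl2, 0 °C to rt; then I2, THF, −30 to 0 °C
Reagents that add atoms: trimethylaluminium, C[Al](C)C; iodine, II
Why: Zirconium-catalysed syn-methylalumination of the terminal alkyne (Negishi carboalumination) puts methyl on the internal and aluminium on the terminal carbon, and iodinolysis with retention should give the (E)-iodide of the C22=C23 unit.

**Step 7**
Reactants: 9 (6S)-6-[(3E)-4-iodo-3-methylbut-3-en-1-yl]-1,5,5-trimethylcyclohex-1-ene; 10 (4-bromobut-1-yn-1-yl)trimethylsilane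
Product: 12 trimethyl{(5E)-6-methyl-8-[(1S)-2,6,6-trimethylcyclohex-2-en-1-yl]oct-5-en-1-yn-1-yl}silane, via alkylzinc bromide 11 (not isolated)
Conditions: 10, Zn dust, LiCl, THF, 50 °C; then 9, PdCl2(dppf) (3 mol%), THF, rt to 40 °C
Reagents that add atoms: none
Why: Negishi coupling of a primary alkylzinc with an alkenyl iodide retains the (E) geometry, and the chelating diphosphine suppresses β-hydride elimination.

**Step 8**
Reactants: 12 trimethyl{(5E)-6-methyl-8-[(1S)-2,6,6-trimethylcyclohex-2-en-1-yl]oct-5-en-1-yn-1-yl}silane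
Product: 13 (6S)-1,5,5-trimethyl-6-[(3E)-3-methyloct-3-en-7-yn-1-yl]cyclohex-1-ene
Conditions: K2CO3, MeOH, rt
Reagents that add atoms: none
Why: Methoxide-mediated protodesilylation of the alkynylsilane frees the terminal alkyne.

**Step 9**
Reactants: 13 (6S)-1,5,5-trimethyl-6-[(3E)-3-methyloct-3-en-7-yn-1-yl]cyclohex-1-ene
Product: 15 (6S)-6-[(3E,7E)-8-iodo-3,7-dimethylocta-3,7-dien-1-yl]-1,5,5-trimethylcyclohex-1-ene, via dienylalane 14 (not isolated)
Conditions: AlMe3 (2.5 equiv), Cp2ZrCl2 (0.2 equiv), CH2Cl2, 0 °C to rt; then I2, THF, −30 to 0 °C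
Reagents that add atoms: trimethylaluminium, C[Al](C)C; iodine, II
Why: A second Negishi carboalumination–iodinolysis installs the C19 methyl and the (E)-C18=C19 geometry by syn addition, the trisubstituted alkenes being inert.

**Step 10**
Reactants: 16 (6R)-8-bromo-2,6-dimethyloct-2-ene [(R)-citronellyl bromide]
Product: 18 (2E,6R)-8-bromo-2,6-dimethyloct-2-enal, via allylic alcohol 17 (not isolated)
Conditions: SeO2 (0.3 equiv), t-BuOOH, salicylic acid (cat.), CH2Cl2, rt; then MnO2, CH2Cl2, rt on the crude mixture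
Reagents that add atoms: tert-butyl hydroperoxide, CC(C)(C)OO (oxygen relayed by selenium dioxide, O=[Se]=O)
Why: Riley allylic oxidation (ene reaction then [2,3]-shift) attacks the (E)-methyl of the trisubstituted alkene selectively, and MnO2 converges the alcohol/aldehyde mixture on the (E)-enal.

**Step 11**
Reactants: 18 (2E,6R)-8-bromo-2,6-dimethyloct-2-enal
Product: 19 (3E,7R)-9-bromo-3,7-dimethylnona-1,3-diene
Conditions: Ph3PCH3Br, KOt-Bu, THF, 0 °C; then 18, −78 to 0 °C
Reagents that add atoms: methyltriphenylphosphonium bromide, C[P+](c1ccccc1)(c1ccccc1)c1ccccc1.[Br-]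
Why: Wittig methylenation of the enal should give the conjugated diene with the (E)-trisubstituted alkene unchanged, the primary bromide being too slow an electrophile for the ylide at low temperature.

**Step 12**
Reactants: 10 (4-bromobut-1-yn-1-yl)trimethylsilane; 20 (2R)-3-bromo-2-methylpropan-1-ol
Product: 22 (2S)-2-methyl-7-(trimethylsilyl)hept-6-yn-1-ol, via Grignard reagent 21 (not isolated)
Conditions: 10, Mg turnings, THF, rt; 20, MeMgCl (1.0 equiv), THF, −20 °C; then 21 (1.5 equiv), Li2CuCl4 (3 mol%), NMP, −20 °C to rt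
Reagents that add atoms: none
Why: Copper-catalysed Grignard–alkyl bromide cross-coupling on the magnesium alkoxide of 20 forms C5–C6 without touching the stereocentre, which is not a reacting carbon (the descriptor changes only because the CIP priorities change).

**Step 13**
Reactants: 22 (2S)-2-methyl-7-(trimethylsilyl)hept-6-yn-1-ol
Product: 23 (2S)-2-methylhept-6-yn-1-ol
Conditions: K2CO3, MeOH, rt
Reagents that add atoms: none
Why: Protodesilylation of the alkynylsilane.

**Step 14**
Reactants: 24 1,4-dimethoxy-2-methylnaphthalene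
Product: 25 2-(chloromethyl)-1,4-dimethoxy-3-methylnaphthalene
Conditions: (CH2O)n, HCl (gas), AcOH, rt
Reagents that add atoms: formaldehyde (as paraformaldehyde), C=O; hydrogen chloride, Cl
Why: Blanc chloromethylation should occur at the only free position of the doubly methoxy-activated ring.

**Step 15**
Reactants: 23 (2S)-2-methylhept-6-yn-1-ol; 25 2-(chloromethyl)-1,4-dimethoxy-3-methylnaphthalene
Product: 27 (2S,6E)-8-(1,4-dimethoxy-3-methylnaphthalen-2-yl)-2,6-dimethyloct-6-en-1-ol, via alkenylalane 26 (not isolated)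
Conditions: AlMe3 (3.5 equiv), Cp2ZrCl2 (0.25 equiv), ClCH2CH2Cl, 0 °C to rt; volatiles removed; then 25, NiCl2(PPh3)2 (5 mol%) reduced with n-BuLi (10 mol%) to zerovalent nickel, THF, rt
Reagents that add atoms: trimethylaluminium, C[Al](C)C
Why: Negishi carboalumination of the terminal alkyne (hydroxyl masked in situ as its dimethylaluminium alkoxide) followed by nickel-catalysed alkenyl–benzyl cross-coupling with retention should give the (E)-C2=C3 alkene and the C1–C2 bond in one flask.

**Step 16**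
Reactants: 27 (2S,6E)-8-(1,4-dimethoxy-3-methylnaphthalen-2-yl)-2,6-dimethyloct-6-en-1-ol
Product: 28 (2S,6E)-8-(1,4-dimethoxy-3-methylnaphthalen-2-yl)-2,6-dimethyloct-6-en-1-yl 4-methylbenzenesulfonate
Conditions: TsCl, Et3N, DMAP (cat.), CH2Cl2, 0 °C to rt
Reagents that add atoms: 4-toluenesulfonyl chloride, Cc1ccc(cc1)S(Cl)(=O)=O
Why: Sulfonylation of the primary alcohol gives the leaving group for the sp3–sp3 coupling.

**Step 17**
Reactants: 19 (3E,7R)-9-bromo-3,7-dimethylnona-1,3-diene; 28 (2S,6E)-8-(1,4-dimethoxy-3-methylnaphthalen-2-yl)-2,6-dimethyloct-6-en-1-yl 4-methylbenzenesulfonate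
Product: 30 2-[(2E,7R,11S,14E)-3,7,11,15-tetramethylheptadeca-2,14,16-trien-1-yl]-1,4-dimethoxy-3-methylnaphthalene, via Grignard reagent 29 (not isolated)
Conditions: 19, Mg turnings, THF, rt; then 28, Li2CuCl4 (5 mol%), THF, −78 to 0 °C
Reagents that add atoms: none
Why: Copper-catalysed coupling of a primary Grignard reagent with a primary tosylate forms C8–C9 by SN2-type displacement, and both methyl stereocentres are carried over unchanged because neither is a reacting carbon.

**Step 18**
Reactants: 30 2-[(2E,7R,11S,14E)-3,7,11,15-tetramethylheptadeca-2,14,16-trien-1-yl]-1,4-dimethoxy-3-methylnaphthalene; 15 (6S)-6-[(3E,7E)-8-iodo-3,7-dimethylocta-3,7-dien-1-yl]-1,5,5-trimethylcyclohex-1-ene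
Product: 32 2-[(2E,7R,11S,14E,18E,22E)-3,7,11,15,19,23-hexamethyl-25-[(1S)-2,6,6-trimethylcyclohex-2-en-1-yl]pentacosa-2,14,18,22-tetraen-1-yl]-1,4-dimethoxy-3-methylnaphthalene, via homoallylborane 31 (not isolated)
Conditions: 30, 9-BBN (1.1 equiv), THF, 0 °C to rt; then 15, PdCl2(dppf) (5 mol%), AsPh3 (5 mol%), Cs2CO3 (3 equiv), DMF/THF/H2O, rt
Reagents that add atoms: none
Why: 9-BBN adds H–B syn and anti-Markovnikov to the only monosubstituted alkene of 30 (boron on the terminal carbon C17) to give homoallylborane 31, whose base-activated primary alkyl group is transferred to the alkenylpalladium iodide formed from 15 and zerovalent palladium, and reductive elimination forges C17–C18. The closest known reaction type is the B-alkyl Suzuki–Miyaura coupling of 9-BBN-derived primary alkylboranes with (E)-2-methyl-1-iodoalkenes. No ring is closed and no stereocentre is created; the (E) geometry of C18=C19 is carried over with retention from 15, and C7, C11 and the ring stereocentre lie far from the reacting atoms. The step needs chemoselectivity (terminal CH=CH2 over the trisubstituted C2=C3 alkene and the internal diene bond), regioselectivity (boron at C17, not C16) and sp3–sp2 coupling without β-hydride elimination; the bulk of 9-BBN, the fact that the monoadduct keeps only trisubstituted alkenes, and the wide-bite-angle dppf ligand should secure these. In one operation the temporary C16=C17 unsaturation is consumed and the complete carbon skeleton, with all five alkenes and all three stereocentres, is in hand.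

**Step 19**
Reactants: 32 2-[(2E,7R,11S,14E,18E,22E)-3,7,11,15,19,23-hexamethyl-25-[(1S)-2,6,6-trimethylcyclohex-2-en-1-yl]pentacosa-2,14,18,22-tetraen-1-yl]-1,4-dimethoxy-3-methylnaphthalene
Product: 33 2-methyl-3-[(2E,7R,11S,14E,18E,22E)-3,7,11,15,19,23-hexamethyl-25-[(1S)-2,6,6-trimethylcyclohex-2-en-1-yl]pentacosa-2,14,18,22-tetraen-1-yl]naphthalene-1,4-dione
Conditions: (NH4)2Ce(NO3)6 (2.5 equiv), MeCN/CH2Cl2/H2O, 0 °C
Reagents that add atoms: water, O
Why: Oxidative demethylation of the hydroquinone dimethyl ether by tetravalent cerium (arene radical cation, ipso attack of water, loss of methanol) should unveil the quinone faster than the isolated trisubstituted alkenes are oxidised.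

**Compound list**

1 | 2,4,4-trimethylcyclohex-2-en-1-one | CC1=CC(C)(C)CCC1=O | starting material
2 | (1R)-2,4,4-trimethylcyclohex-2-en-1-ol | O[C@@H]1CCC(C)(C)C=C1C | intermediate
3 | 1-ethoxy-1-{[(1R)-2,4,4-trimethylcyclohex-2-en-1-yl]oxy}ethene (ketene acetal) | C=C(OCC)O[C@@H]1CCC(C)(C)C=C1C | intermediate
4 | ethyl 2-[(1S)-2,6,6-trimethylcyclohex-2-en-1-yl]acetate | CC1=CCCC(C)(C)[C@@H]1CC(=O)OCC | intermediate
5 | 2-[(1S)-2,6,6-trimethylcyclohex-2-en-1-yl]ethan-1-ol | CC1=CCCC(C)(C)[C@@H]1CCO | intermediate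
6 | (6S)-6-(2-iodoethyl)-1,5,5-trimethylcyclohex-1-ene | CC1=CCCC(C)(C)[C@@H]1CCI | intermediate
7 | (6S)-6-(but-3-yn-1-yl)-1,5,5-trimethylcyclohex-1-ene | CC1=CCCC(C)(C)[C@@H]1CCC#C | intermediate
8 | dimethyl{(1E)-2-methyl-4-[(1S)-2,6,6-trimethylcyclohex-2-en-1-yl]but-1-en-1-yl}alane | CC1=CCCC(C)(C)[C@@H]1CC/C(C)=C/[Al](C)C | intermediate
9 | (6S)-6-[(3E)-4-iodo-3-methylbut-3-en-1-yl]-1,5,5-trimethylcyclohex-1-ene | CC1=CCCC(C)(C)[C@@H]1CC/C(C)=C/I | intermediate
10 | (4-bromobut-1-yn-1-yl)trimethylsilane | C[Si](C)(C)C#CCCBr | starting material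
11 | [4-(trimethylsilyl)but-3-yn-1-yl]zinc bromide | C[Si](C)(C)C#CCC[Zn]Br | intermediate
12 | trimethyl{(5E)-6-methyl-8-[(1S)-2,6,6-trimethylcyclohex-2-en-1-yl]oct-5-en-1-yn-1-yl}silane | CC1=CCCC(C)(C)[C@@H]1CC/C(C)=C/CCC#C[Si](C)(C)C | intermediate
13 | (6S)-1,5,5-trimethyl-6-[(3E)-3-methyloct-3-en-7-yn-1-yl]cyclohex-1-ene | CC1=CCCC(C)(C)[C@@H]1CC/C(C)=C/CCC#C | intermediate
14 | {(1E,5E)-2,6-dimethyl-8-[(1S)-2,6,6-trimethylcyclohex-2-en-1-yl]octa-1,5-dien-1-yl}dimethylalane | CC1=CCCC(C)(C)[C@@H]1CC/C(C)=C/CC/C(C)=C/[Al](C)C | intermediate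
15 | (6S)-6-[(3E,7E)-8-iodo-3,7-dimethylocta-3,7-dien-1-yl]-1,5,5-trimethylcyclohex-1-ene | CC1=CCCC(C)(C)[C@@H]1CC/C(C)=C/CC/C(C)=C/I | intermediate
16 | (6R)-8-bromo-2,6-dimethyloct-2-ene [(R)-citronellyl bromide] | CC(C)=CCC[C@@H](C)CCBr | starting material
17 | (2E,6R)-8-bromo-2,6-dimethyloct-2-en-1-ol | OC/C(C)=C/CC[C@@H](C)CCBr | intermediate
18 | (2E,6R)-8-bromo-2,6-dimethyloct-2-enal | O=C/C(C)=C/CC[C@@H](C)CCBr | intermediate
19 | (3E,7R)-9-bromo-3,7-dimethylnona-1,3-diene | C=C/C(C)=C/CC[C@@H](C)CCBr | intermediate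
20 | (2R)-3-bromo-2-methylpropan-1-ol | OC[C@@H](C)CBr | starting material
21 | [4-(trimethylsilyl)but-3-yn-1-yl]magnesium bromide | C[Si](C)(C)C#CCC[Mg]Br | intermediate
22 | (2S)-2-methyl-7-(trimethylsilyl)hept-6-yn-1-ol | OC[C@@H](C)CCCC#C[Si](C)(C)C | intermediate
23 | (2S)-2-methylhept-6-yn-1-ol | OC[C@@H](C)CCCC#C | intermediate
24 | 1,4-dimethoxy-2-methylnaphthalene | COc1cc(C)c(OC)c2ccccc12 | starting material
25 | 2-(chloromethyl)-1,4-dimethoxy-3-methylnaphthalene | COc1c(CCl)c(C)c(OC)c2ccccc12 | intermediate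
26 | {(1E,6S)-7-[(dimethylalumanyl)oxy]-2,6-dimethylhept-1-en-1-yl}dimethylalane | C[Al](C)OC[C@@H](C)CCC/C(C)=C/[Al](C)C | intermediate
27 | (2S,6E)-8-(1,4-dimethoxy-3-methylnaphthalen-2-yl)-2,6-dimethyloct-6-en-1-ol | OC[C@@H](C)CCC/C(C)=C/Cc1c(C)c(OC)c2ccccc2c1OC | intermediate
28 | (2S,6E)-8-(1,4-dimethoxy-3-methylnaphthalen-2-yl)-2,6-dimethyloct-6-en-1-yl 4-methylbenzenesulfonate | Cc1ccc(cc1)S(=O)(=O)OC[C@@H](C)CCC/C(C)=C/Cc1c(C)c(OC)c2ccccc2c1OC | intermediate
29 | [(3R,6E)-3,7-dimethylnona-6,8-dien-1-yl]magnesium bromide | C=C/C(C)=C/CC[C@@H](C)CC[Mg]Br | intermediate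
30 | 2-[(2E,7R,11S,14E)-3,7,11,15-tetramethylheptadeca-2,14,16-trien-1-yl]-1,4-dimethoxy-3-methylnaphthalene | C=C/C(C)=C/CC[C@@H](C)CCC[C@@H](C)CCC/C(C)=C/Cc1c(C)c(OC)c2ccccc2c1OC | intermediate
31 | 9-[(3E,7S,11R,15E)-17-(1,4-dimethoxy-3-methylnaphthalen-2-yl)-3,7,11,15-tetramethylheptadeca-3,15-dien-1-yl]-9-borabicyclo[3.3.1]nonane | B1(CC/C(C)=C/CC[C@@H](C)CCC[C@@H](C)CCC/C(C)=C/Cc2c(C)c(OC)c3ccccc3c2OC)C2CCCC1CCC2 | intermediate
32 | 2-[(2E,7R,11S,14E,18E,22E)-3,7,11,15,19,23-hexamethyl-25-[(1S)-2,6,6-trimethylcyclohex-2-en-1-yl]pentacosa-2,14,18,22-tetraen-1-yl]-1,4-dimethoxy-3-methylnaphthalene | CC1=CCCC(C)(C)[C@@H]1CC/C(C)=C/CC/C(C)=C/CC/C(C)=C/CC[C@@H](C)CCC[C@@H](C)CCC/C(C)=C/Cc1c(C)c(OC)c2ccccc2c1OC | intermediate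
33 | 2-methyl-3-[(2E,7R,11S,14E,18E,22E)-3,7,11,15,19,23-hexamethyl-25-[(1S)-2,6,6-trimethylcyclohex-2-en-1-yl]pentacosa-2,14,18,22-tetraen-1-yl]naphthalene-1,4-dione | CC1=CCCC(C)(C)[C@@H]1CC/C(C)=C/CC/C(C)=C/CC/C(C)=C/CC[C@@H](C)CCC[C@@H](C)CCC/C(C)=C/CC1=C(C)C(=O)c2ccccc2C1=O | target

**Step count and risks**

Total step count: 19. Longest linear sequence: 11 steps (steps 1 to 9, then 18 and 19).

Steps most likely to fail:

1. Step 18. What may go wrong: slow transfer of the homoallyl group from boron to palladium under the aqueous basic conditions, so that protodeboronation of 31 and β-hydride elimination from the alkylpalladium intermediate compete with coupling. Fallback (polarity kept, metal changed to zinc, anhydrous): the route sets out from 30, which is hydroborated with 9-BBN and oxidised with NaOH/H2O2 to the primary alcohol (3E,7S,11R,15E)-17-(1,4-dimethoxy-3-methylnaphthalen-2-yl)-3,7,11,15-tetramethylheptadeca-3,15-dien-1-ol F1. I2/PPh3/imidazole should convert it into the homoallylic iodide 2-[(2E,7R,11S,14E)-17-iodo-3,7,11,15-tetramethylheptadeca-2,14-dien-1-yl]-1,4-dimethoxy-3-methylnaphthalene F2. LiCl-assisted insertion of Zn dust (THF, 40 °C) should give the corresponding alkylzinc iodide F3, which is coupled with 15 under PdCl2(dppf) catalysis in THF (alkyl–alkenyl Negishi coupling) and comes back to the route at 32.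

2. Step 17. What may go wrong: Wurtz-type homocoupling and radical cyclisation onto the diene while the Grignard reagent forms, and sluggish displacement at the β-branched tosylate. Fallback (stabilised carbanion instead of organomagnesium): the route sets out from 19 and 27. Bromide 19 with PhSO2Na in DMF should give {[(3R,6E)-3,7-dimethylnona-6,8-dien-1-yl]sulfonyl}benzene F4. Alcohol 27 with I2/PPh3/imidazole should give 2-[(2E,7S)-8-iodo-3,7-dimethyloct-2-en-1-yl]-1,4-dimethoxy-3-methylnaphthalene F5. Deprotonation of F4 with n-BuLi (THF/DMPU, −78 °C) and alkylation with F5 should give the C9-phenylsulfonyl derivative of 30 (epimers at C9) F6. Reductive desulfonylation with sodium amalgam (Na/Hg, Na2HPO4, MeOH, −20 °C), which leaves unactivated dienes alone, comes back to the route at 30.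

3. Step 15. What may go wrong: alkenyl transfer from aluminium to nickel is retarded by the neighbouring aluminium alkoxide, so that protodemetallation of 26 and reductive homocoupling of 25 take over. Fallback (reversed polarity at C1–C2): the route sets out from 23 and 25. Carboalumination of 23 as in step 15 followed by iodinolysis should give the isolable (2S,6E)-7-iodo-2,6-dimethylhept-6-en-1-ol F7. LiCl-assisted zinc insertion into 25 should give [(1,4-dimethoxy-3-methylnaphthalen-2-yl)methyl]zinc chloride F8. Negishi coupling of F7 with F8 (2.2 equiv, the first equivalent taking the hydroxyl proton) under Pd(PPh3)4 in THF comes back to the route at 27.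

**Further compounds**

F1 | step 18 | (3E,7S,11R,15E)-17-(1,4-dimethoxy-3-methylnaphthalen-2-yl)-3,7,11,15-tetramethylheptadeca-3,15-dien-1-ol | OCC/C(C)=C/CC[C@@H](C)CCC[C@@H](C)CCC/C(C)=C/Cc1c(C)c(OC)c2ccccc2c1OC
F2 | step 18 | 2-[(2E,7R,11S,14E)-17-iodo-3,7,11,15-tetramethylheptadeca-2,14-dien-1-yl]-1,4-dimethoxy-3-methylnaphthalene | ICC/C(C)=C/CC[C@@H](C)CCC[C@@H](C)CCC/C(C)=C/Cc1c(C)c(OC)c2ccccc2c1OC
F3 | step 18 | [(3E,7S,11R,15E)-17-(1,4-dimethoxy-3-methylnaphthalen-2-yl)-3,7,11,15-tetramethylheptadeca-3,15-dien-1-yl]zinc iodide | I[Zn]CC/C(C)=C/CC[C@@H](C)CCC[C@@H](C)CCC/C(C)=C/Cc1c(C)c(OC)c2ccccc2c1OC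
F4 | step 17 | {[(3R,6E)-3,7-dimethylnona-6,8-dien-1-yl]sulfonyl}benzene | C=C/C(C)=C/CC[C@@H](C)CCS(=O)(=O)c1ccccc1
F5 | step 17 | 2-[(2E,7S)-8-iodo-3,7-dimethyloct-2-en-1-yl]-1,4-dimethoxy-3-methylnaphthalene | IC[C@@H](C)CCC/C(C)=C/Cc1c(C)c(OC)c2ccccc2c1OC
F6 | step 17 | C9-phenylsulfonyl derivative of 30 (epimers at C9) | C=C/C(C)=C/CC[C@@H](C)CC(S(=O)(=O)c1ccccc1)C[C@@H](C)CCC/C(C)=C/Cc1c(C)c(OC)c2ccccc2c1OC
F7 | step 15 | (2S,6E)-7-iodo-2,6-dimethylhept-6-en-1-ol | OC[C@@H](C)CCC/C(C)=C/I
F8 | step 15 | [(1,4-dimethoxy-3-methylnaphthalen-2-yl)methyl]zinc chloride | Cl[Zn]Cc1c(C)c(OC)c2ccccc2c1OC
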